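**Plan**

1. Retrosynthesis: the two aryl silyl ethers come off last. Ring A is then cut at C8–C8a, C5–C6, C7–C8 and C4a–C5 (flavanone numbering, also used for the pyranone atoms that become ring C), giving a C-ring diazoketone and the siloxyalkyne of prenylacetylene. The diazoketone goes back to a pyranone-6-carboxylate, cut at C2–C3 and O1–C8a into the B-ring aldehyde and a C5 acetopyruvate dienolate.
2. Enabling feature: ring A is a benzene bearing C5–OH, C6–prenyl, C7–OH and C8–H, fused to ring C through C8a–O1 and C4a–C4(=O). A carbon substituent flanked by two oxygens is what a vinylketene/ynol ether benzannulation delivers, and C4a=C8a can be supplied as the enol-ether double bond of a dihydropyran-4-one.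
3. Forward order: geranylated B-ring aldehyde, then ring C (aldol and cyclodehydration), then ring A (photochemical benzannulation), then desilylation; the alkyne partner is made separately in two steps.
4. Stereochemistry: the only stereocentre, C2 (S), is set by the Ti–(S)-BINOL-catalysed Mukaiyama aldol and is carried through steps that avoid free base. The E-alkene of the geranyl group is bought with geranyl bromide.

Key step: step 9

Assumption: the Ti–(S)-BINOL catalyst is taken to direct the diene to the Si face of aldehyde 4 (giving 2S); the configuration would be assayed at pyranone 10 and (R)-BINOL used instead, with no other change, if the sense proved opposite.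

Abbreviation: Ar = 3-[(2E)-3,7-dimethylocta-2,6-dien-1-yl]-4-(triisopropylsilyloxy)phenyl (3-geranyl-4-TIPSO-phenyl).

**Route**

Step 1
Reactants: 1 4-hydroxybenzaldehyde; 2 geranyl bromide
Product: 3 3-geranyl-4-hydroxybenzaldehyde
Conditions: KOH (10% aq), 20 °C; then aq HCl to pH 5
Reagents that add atoms: none
Why: Ortho C-alkylation of a phenoxide in water (SN2 at the primary allylic carbon) is the established entry to 3-prenyl- and 3-geranyl-4-hydroxybenzaldehydes; the para position is blocked by the formyl group, the E-alkene is untouched, and O-alkylated and dialkylated material is removed by chromatography.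

Step 2
Reactants: 3 3-geranyl-4-hydroxybenzaldehyde
Product: 4 3-geranyl-4-(triisopropylsilyloxy)benzaldehyde
Conditions: TIPSCl, imidazole, DMF, 20 °C
Reagents that add atoms: chlorotriisopropylsilane, CC(C)[Si](Cl)(C(C)C)C(C)C
Why: Standard phenol silylation; the TIPS ether tolerates the Lewis acid, mild acid, tin hydroxide, diazomethane and light used later and falls together with the ring-A silyl ether in the last step.

Step 3
Reactants: 5 methyl 2,4-dioxopentanoate
Product: 7 methyl (2Z)-2,4-bis(trimethylsilyloxy)penta-2,4-dienoate, via monosilyl enol ether 6 (not isolated)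
Conditions: TMSOTf (2.2 equiv), Et3N (2.6 equiv), Et2O, 0 → 20 °C
Reagents that add atoms: trimethylsilyl trifluoromethanesulfonate, C[Si](C)(C)OS(=O)(=O)C(F)(F)F
Why: Silyl triflate/amine enol silylation (Simchen conditions): the keto ester is already enolised at C2 and is silylated there first, after which the remaining methyl ketone is converted into its terminal silyl enol ether, giving a 2-siloxydiene of the Danishefsky–Chan family.

Step 4
Reactants: 4 3-geranyl-4-(triisopropylsilyloxy)benzaldehyde; 7 methyl (2Z)-2,4-bis(trimethylsilyloxy)penta-2,4-dienoate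
Product: 10 methyl (2S)-2-Ar-4-oxo-3,4-dihydro-2H-pyran-6-carboxylate, via silyl aldol adduct 8 (not isolated), via hemiketal 9 (not isolated)
Conditions: (S)-BINOL (20 mol %), Ti(OiPr)4 (10 mol %), 4 Å MS, Et2O, –20 °C; then CF3CO2H (0.3 equiv), CH2Cl2, 0 → 20 °C
Reagents that add atoms: none
Why: Catalytic asymmetric Mukaiyama aldol at the CH2 terminus of the siloxydiene (Keck-type Ti–BINOL aldol/dihydropyranone annulation), in which the chiral titanium complex is expected to leave the Si face of the aldehyde open and so set C2 as S; catalytic acid then removes the silyl groups, the benzylic hydroxyl adds to the α-keto ester carbonyl, and the hemiketal dehydrates to the vinylogous ester.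

Step 5
Reactants: 10 methyl (2S)-2-Ar-4-oxo-3,4-dihydro-2H-pyran-6-carboxylate
Product: 12 (2S)-2-Ar-4-oxo-3,4-dihydro-2H-pyran-6-carboxylic acid, via trimethylstannyl ester 11 (not isolated)
Conditions: Me3SnOH (4 equiv), ClCH2CH2Cl, 70 °C; then cold 0.5 M HCl wash
Reagents that add atoms: trimethyltin hydroxide, C[Sn](C)(C)O
Why: Trimethyltin hydroxide ester cleavage (Nicolaou conditions) runs through the stannyl ester under essentially neutral conditions, which should spare the aryl silyl ether and avoid the retro-oxa-Michael opening of the β-aryl-β-alkoxy ketone that would racemise C2 in aqueous hydroxide.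

Step 6
Reactants: 12 (2S)-2-Ar-4-oxo-3,4-dihydro-2H-pyran-6-carboxylic acid
Product: 14 (2S)-6-(diazoacetyl)-2-Ar-2,3-dihydro-4H-pyran-4-one, via acid chloride 13 (not isolated)
Conditions: 1-chloro-N,N,2-trimethylprop-1-en-1-amine (1.2 equiv), CH2Cl2, 0 → 20 °C; then CH2N2 (2.5 equiv), Et2O, –20 → 0 °C; AcOH quench
Reagents that add atoms: diazomethane, C=[N+]=[N-]; 1-chloro-N,N,2-trimethylprop-1-en-1-amine, CC(C)=C(Cl)N(C)C (chlorine of 13 only)
Why: Arndt–Eistert-type acylation of diazomethane: the Ghosez chloroenamine forms the acid chloride without liberating HCl (safe for the silyl ether and the trisubstituted alkenes), the second equivalent of diazomethane takes up HCl, and the acylation is kept cold and short so that it outruns dipolar addition to the enedione double bond.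

Step 7
Reactants: 15 prenyl bromide; 16 ethynylmagnesium bromide
Product: 17 5-methylhex-4-en-1-yne
Conditions: CuCl (5 mol %), THF, 0 → 50 °C (16 in excess)
Reagents that add atoms: none
Why: Copper(I)-catalysed SN2 coupling of an alkynyl Grignard reagent with a primary allylic bromide gives the skipped enyne; attack at the unhindered CH2 terminus is favoured over the SN2′ path that would create a quaternary carbon.

Step 8
Reactants: 17 5-methylhex-4-en-1-yne
Product: 20 triisopropyl[(5-methylhex-4-en-1-yn-1-yl)oxy]silane, via lithium acetylide 18 (not isolated), via lithium ynolate 19 (not isolated)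
Conditions: n-BuLi, THF, –78 °C; t-BuOOLi (from t-BuOOH + LiHMDS), –78 → 0 °C; TIPSOTf, –78 → 0 °C
Reagents that add atoms: tert-butyl hydroperoxide, CC(C)(C)OO; triisopropylsilyl trifluoromethanesulfonate, CC(C)[Si](OS(=O)(=O)C(F)(F)F)(C(C)C)C(C)C
Why: Julia oxidation of a lithium acetylide by lithium tert-butyl peroxide gives the lithium ynolate, which the bulky silyl triflate silylates on oxygen to the isolable triisopropylsiloxyalkyne.

Step 9
Reactants: 14 (2S)-6-(diazoacetyl)-2-Ar-2,3-dihydro-4H-pyran-4-one; 20 triisopropyl[(5-methylhex-4-en-1-yn-1-yl)oxy]silane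
Product: 25 (2S)-2-Ar-5-hydroxy-6-(3-methylbut-2-en-1-yl)-7-(triisopropylsilyloxy)-2,3-dihydro-4H-chromen-4-one, via vinylketene 21 (not isolated), via vinylcyclobutenone 22 (not isolated), via dienylketene 23 (not isolated), via cyclohexadienone 24 (not isolated)
Conditions: hν (440 nm LEDs), 20 (1.3 equiv), ClCH2CH2Cl (0.05 M), 20 °C; then 80 °C
Reagents that add atoms: none
Why: Excitation of the diazoketone, the only chromophore that absorbs at this wavelength, expels N2 with 1,2-shift of the pyranone enol-ether carbon (Wolff rearrangement), forming C8–C8a and vinylketene 21 whose vinyl unit is the C4a=C8a bond. The polarised siloxyalkyne attacks the ketene carbonyl carbon through its prenyl-bearing carbon and closes to the 2-prenyl-3-siloxy-4-vinylcyclobutenone 22 ([2+2], forming C5–C6 and C7–C8). At 80 °C reversible conrotatory 4π opening gives dienylketene 23, whose isomer with the pyranone turned inward closes the six-membered ring A by 6π electrocyclisation (C4a–C5); dienone 24 then enolises to the C5 phenol hydrogen-bonded to C4=O. This is the diazoketone (photo-Wolff) form of the Danheiser benzannulation with siloxyalkynes, which gives resorcinol monosilyl ethers. No stereocentre is formed, and C2 lies outside all bond changes in a neutral medium. The step needs the [2+2] regiochemistry that puts prenyl between the two oxygens (C6, not C8), which the ynol-ether polarity secures, and selective excitation of the diazoketone, which the long wavelength secures against enone, aryl ketone and alkene photochemistry.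

Step 10
Reactants: 25 7,4′-bis-O-TIPS derivative of the target
Product: 27 target, via its 4′-O-TIPS derivative 26 (not isolated)
Conditions: TBAF (3 equiv), AcOH (3.5 equiv), THF, 0 → 20 °C
Reagents that add atoms: none
Why: Fluoride cleavage of both aryl silyl ethers (the C7 ether para to the carbonyl first), buffered with acetic acid so that no phenoxide forms that could open the flavanone ring and racemise C2, and free of the strong acid that would cyclise prenyl or geranyl onto a neighbouring phenol.

**Compound list**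

1 | 4-hydroxybenzaldehyde | O=Cc1ccc(O)cc1 | starting material
2 | geranyl bromide, (2E)-1-bromo-3,7-dimethylocta-2,6-diene | CC(C)=CCC/C(C)=C/CBr | starting material
3 | 3-geranyl-4-hydroxybenzaldehyde | CC(C)=CCC/C(C)=C/Cc1cc(C=O)ccc1O | intermediate
4 | 3-geranyl-4-(triisopropylsilyloxy)benzaldehyde | CC(C)=CCC/C(C)=C/Cc1cc(C=O)ccc1O[Si](C(C)C)(C(C)C)C(C)C | intermediate
5 | methyl 2,4-dioxopentanoate | COC(=O)C(=O)CC(C)=O | starting material
6 | methyl (2Z)-4-oxo-2-(trimethylsilyloxy)pent-2-enoate | COC(=O)/C(O[Si](C)(C)C)=C/C(C)=O | intermediate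
7 | methyl (2Z)-2,4-bis(trimethylsilyloxy)penta-2,4-dienoate | COC(=O)/C(O[Si](C)(C)C)=C/C(=C)O[Si](C)(C)C | intermediate
8 | methyl (2Z,6S)-6-Ar-4-oxo-2,6-bis(trimethylsilyloxy)hex-2-enoate | CC(C)=CCC/C(C)=C/Cc1cc([C@H](CC(=O)/C=C(\O[Si](C)(C)C)C(=O)OC)O[Si](C)(C)C)ccc1O[Si](C(C)C)(C(C)C)C(C)C | intermediate
9 | methyl (6S)-6-Ar-2-hydroxy-4-oxooxane-2-carboxylate (both C2 epimers) | CC(C)=CCC/C(C)=C/Cc1cc([C@@H]2CC(=O)CC(O)(C(=O)OC)O2)ccc1O[Si](C(C)C)(C(C)C)C(C)C | intermediate
10 | methyl (2S)-2-Ar-4-oxo-3,4-dihydro-2H-pyran-6-carboxylate | CC(C)=CCC/C(C)=C/Cc1cc([C@@H]2CC(=O)C=C(C(=O)OC)O2)ccc1O[Si](C(C)C)(C(C)C)C(C)C | intermediate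
11 | trimethylstannyl (2S)-2-Ar-4-oxo-3,4-dihydro-2H-pyran-6-carboxylate | CC(C)=CCC/C(C)=C/Cc1cc([C@@H]2CC(=O)C=C(C(=O)O[Sn](C)(C)C)O2)ccc1O[Si](C(C)C)(C(C)C)C(C)C | intermediate
12 | (2S)-2-Ar-4-oxo-3,4-dihydro-2H-pyran-6-carboxylic acid | CC(C)=CCC/C(C)=C/Cc1cc([C@@H]2CC(=O)C=C(C(=O)O)O2)ccc1O[Si](C(C)C)(C(C)C)C(C)C | intermediate
13 | (2S)-2-Ar-4-oxo-3,4-dihydro-2H-pyran-6-carbonyl chloride | CC(C)=CCC/C(C)=C/Cc1cc([C@@H]2CC(=O)C=C(C(=O)Cl)O2)ccc1O[Si](C(C)C)(C(C)C)C(C)C | intermediate
14 | (2S)-6-(diazoacetyl)-2-Ar-2,3-dihydro-4H-pyran-4-one | CC(C)=CCC/C(C)=C/Cc1cc([C@@H]2CC(=O)C=C(C(=O)C=[N+]=[N-])O2)ccc1O[Si](C(C)C)(C(C)C)C(C)C | intermediate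
15 | prenyl bromide, 1-bromo-3-methylbut-2-ene | CC(C)=CCBr | starting material
16 | ethynylmagnesium bromide | C#C[Mg]Br | starting material
17 | 5-methylhex-4-en-1-yne | C#CCC=C(C)C | intermediate
18 | (5-methylhex-4-en-1-yn-1-yl)lithium | [Li]C#CCC=C(C)C | intermediate
19 | lithium 5-methylhex-4-en-1-yn-1-olate | [Li]OC#CCC=C(C)C | intermediate
20 | triisopropyl[(5-methylhex-4-en-1-yn-1-yl)oxy]silane | CC(C)=CCC#CO[Si](C(C)C)(C(C)C)C(C)C | intermediate
21 | (2S)-2-Ar-6-(2-oxoethenyl)-2,3-dihydro-4H-pyran-4-one (vinylketene) | CC(C)=CCC/C(C)=C/Cc1cc([C@@H]2CC(=O)C=C(C=C=O)O2)ccc1O[Si](C(C)C)(C(C)C)C(C)C | intermediate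
22 | 4-[(2S)-2-Ar-4-oxo-3,4-dihydro-2H-pyran-6-yl]-2-(3-methylbut-2-en-1-yl)-3-(triisopropylsilyloxy)cyclobut-2-en-1-one (both C4 epimers) | CC(C)=CCC/C(C)=C/Cc1cc([C@@H]2CC(=O)C=C(C3C(=O)C(CC=C(C)C)=C3O[Si](C(C)C)(C(C)C)C(C)C)O2)ccc1O[Si](C(C)C)(C(C)C)C(C)C | intermediate
23 | (2S)-2-Ar-6-[(1E)-3-(3-methylbut-2-en-1-yl)-4-oxo-2-(triisopropylsilyloxy)buta-1,3-dien-1-yl]-2,3-dihydro-4H-pyran-4-one (dienylketene) | CC(C)=CCC/C(C)=C/Cc1cc([C@@H]2CC(=O)C=C(/C=C(/O[Si](C(C)C)(C(C)C)C(C)C)C(CC=C(C)C)=C=O)O2)ccc1O[Si](C(C)C)(C(C)C)C(C)C | intermediate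
24 | (2S)-2-Ar-6-(3-methylbut-2-en-1-yl)-7-(triisopropylsilyloxy)-2,3-dihydro-4aH-chromene-4,5-dione (4a-H keto tautomer) | CC(C)=CCC/C(C)=C/Cc1cc([C@@H]2CC(=O)C3C(=O)C(CC=C(C)C)=C(O[Si](C(C)C)(C(C)C)C(C)C)C=C3O2)ccc1O[Si](C(C)C)(C(C)C)C(C)C | intermediate
25 | 7,4′-bis-O-TIPS derivative of the target | CC(C)=CCC/C(C)=C/Cc1cc([C@@H]2CC(=O)c3c(cc(O[Si](C(C)C)(C(C)C)C(C)C)c(CC=C(C)C)c3O)O2)ccc1O[Si](C(C)C)(C(C)C)C(C)C | intermediate
26 | 4′-O-TIPS derivative of the target | CC(C)=CCC/C(C)=C/Cc1cc([C@@H]2CC(=O)c3c(cc(O)c(CC=C(C)C)c3O)O2)ccc1O[Si](C(C)C)(C(C)C)C(C)C | intermediate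
27 | (2S)-2-(3-geranyl-4-hydroxyphenyl)-5,7-dihydroxy-6-(3-methylbut-2-en-1-yl)-2,3-dihydro-4H-chromen-4-one | CC(C)=CCC/C(C)=C/Cc1cc([C@@H]2CC(=O)c3c(cc(O)c(CC=C(C)C)c3O)O2)ccc1O | target

**Totals**

Total step count: 10. Longest linear sequence: 7 steps (1, 2, 4, 5, 6, 9, 10) from 4-hydroxybenzaldehyde.

**Steps most likely to fail**

Step 9 (benzannulation). In the single flask the excited diazoketone or the derived acylcarbene may be intercepted by the electron-rich alkyne or by an alkene (cyclopropenation, furan formation) in competition with the Wolff shift, and photolysis at long wavelength may be slow enough for the siloxyalkyne to degrade. The fallback sets out from 14 and comes back at 22, and separates ketene formation from the alkyne. Diazoketone 14 is irradiated alone in THF–water, so that water traps the ketene (photochemical Arndt–Eistert homologation) and gives [(2S)-2-Ar-4-oxo-3,4-dihydro-2H-pyran-6-yl]acetic acid F1. The Ghosez chloroenamine converts it into [(2S)-2-Ar-4-oxo-3,4-dihydro-2H-pyran-6-yl]acetyl chloride F2. Slow addition of triethylamine to F2 and siloxyalkyne 20 in toluene at 0–20 °C in the dark generates vinylketene 21 by dehydrochlorination in the presence of its trap and should give cyclobutenone 22, which is heated to 80 °C as in step 9 to reach 25.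

Step 4 (asymmetric aldol and ring closure). The ester-bearing diene may turn over slowly, facial discrimination may be incomplete for this electron-rich aldehyde, and the p-silyloxybenzylic C–O bond may ionise during the acid-mediated closure with erosion of optical purity. The fallback sets out from 4 and comes back at 10, using a stoichiometric chiral reagent and a Claisen condensation in place of the diene. Aldehyde 4 is allylated with (–)-B-allyldiisopinocampheylborane (Et2O, –78 °C, ethanolamine work-up), which adds to the Si face of aryl aldehydes, to give (1S)-1-Ar-but-3-en-1-ol F3. TBSOTf and 2,6-lutidine give (1S)-1-Ar-1-(tert-butyldimethylsilyloxy)but-3-ene F4. Tsuji–Wacker oxidation of the terminal alkene (PdCl2, CuCl, O2, DMF–water; the trisubstituted alkenes are inert) gives (4S)-4-Ar-4-(tert-butyldimethylsilyloxy)butan-2-one F5. Kinetic enolisation of the methyl group with LiHMDS at –78 °C and Claisen condensation with dimethyl oxalate give methyl (6S)-6-Ar-6-(tert-butyldimethylsilyloxy)-2,4-dioxohexanoate F6. HF·pyridine removes the alkyl silyl ether, and catalytic camphorsulfonic acid in CH2Cl2 closes and dehydrates hemiketal 9 to pyranone ester 10.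

Step 6 (diazoketone formation). Dipolar cycloaddition of diazomethane to the electron-poor C=C bond of the acid chloride or of the product (pyrazoline formation) may compete with acylation. The fallback sets out from acid 12 through acid chloride 13 and comes back at 14, replacing acylation of diazomethane by diazo transfer. Acid chloride 13 is methylated by Stille–Milstein coupling with tetramethyltin (BnPd(PPh3)2Cl cat., THF, 60 °C) to give (2S)-6-acetyl-2-Ar-2,3-dihydro-4H-pyran-4-one F7. Kinetic deprotonation of the acetyl group (LiHMDS, THF, –78 °C) and acylation with 2,2,2-trifluoroethyl trifluoroacetate give (2S)-2-Ar-6-(4,4,4-trifluoro-3-oxobutanoyl)-2,3-dihydro-4H-pyran-4-one F8, used crude. Detrifluoroacetylative diazo transfer with methanesulfonyl azide, Et3N and water in MeCN then returns diazoketone 14.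

**Further compounds**

F1 | step 9 | [(2S)-2-Ar-4-oxo-3,4-dihydro-2H-pyran-6-yl]acetic acid | CC(C)=CCC/C(C)=C/Cc1cc([C@@H]2CC(=O)C=C(CC(=O)O)O2)ccc1O[Si](C(C)C)(C(C)C)C(C)C
F2 | step 9 | [(2S)-2-Ar-4-oxo-3,4-dihydro-2H-pyran-6-yl]acetyl chloride | CC(C)=CCC/C(C)=C/Cc1cc([C@@H]2CC(=O)C=C(CC(=O)Cl)O2)ccc1O[Si](C(C)C)(C(C)C)C(C)C
F3 | step 4 | (1S)-1-Ar-but-3-en-1-ol | CC(C)=CCC/C(C)=C/Cc1cc([C@H](CC=C)O)ccc1O[Si](C(C)C)(C(C)C)C(C)C
F4 | step 4 | (1S)-1-Ar-1-(tert-butyldimethylsilyloxy)but-3-ene | CC(C)=CCC/C(C)=C/Cc1cc([C@H](CC=C)O[Si](C)(C)C(C)(C)C)ccc1O[Si](C(C)C)(C(C)C)C(C)C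
F5 | step 4 | (4S)-4-Ar-4-(tert-butyldimethylsilyloxy)butan-2-one | CC(C)=CCC/C(C)=C/Cc1cc([C@H](CC(C)=O)O[Si](C)(C)C(C)(C)C)ccc1O[Si](C(C)C)(C(C)C)C(C)C
F6 | step 4 | methyl (6S)-6-Ar-6-(tert-butyldimethylsilyloxy)-2,4-dioxohexanoate | CC(C)=CCC/C(C)=C/Cc1cc([C@H](CC(=O)CC(=O)C(=O)OC)O[Si](C)(C)C(C)(C)C)ccc1O[Si](C(C)C)(C(C)C)C(C)C
F7 | step 6 | (2S)-6-acetyl-2-Ar-2,3-dihydro-4H-pyran-4-one | CC(C)=CCC/C(C)=C/Cc1cc([C@@H]2CC(=O)C=C(C(C)=O)O2)ccc1O[Si](C(C)C)(C(C)C)C(C)C
F8 | step 6 | (2S)-2-Ar-6-(4,4,4-trifluoro-3-oxobutanoyl)-2,3-dihydro-4H-pyran-4-one | CC(C)=CCC/C(C)=C/Cc1cc([C@@H]2CC(=O)C=C(C(=O)CC(=O)C(F)(F)F)O2)ccc1O[Si](C(C)C)(C(C)C)C(C)C
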